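**Plan** (guaiane numbering: ring A = C1–C5, ring B = C1, C5–C10)
Retrosynthesis: the two ester C–O bonds go first (angelate on O8, acetate on O6). Then the C1=C10 double bond of ring B is cut; it is the only alkene of the carbon skeleton, tetrasubstituted and placed at the fusion with ring A, so it opens into a methylidene on C1 of ring A and an isopropenyl end at C10. The open chain is then cut at C7–C8 and C5–C6 (two aldol bonds) and at C4–O (from a C–B bond).
Forward: ring A is 3-methylcyclopent-2-enone; C5–C6 is made by a borylative aldol, C1 is methylenated, C7–C8 is made by a boron aldol with 3-methylbut-3-enal, and ring B is closed by metathesis before the final ester exchange.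
Stereochemistry: C4 from a chiral copper catalyst, C5 from aldol addition anti to the boryl group, C7/C8 from a Z-enolate syn aldol steered by C5, C6 from hydroxyl-directed anti reduction; no stereocentre is created after step 8.

Key step: step 11

Assumption: the C6 carbinol made in step 1 forms as an epimer mixture and is written without configuration in 4–7, because step 4 turns it into a ketone; the bisphosphine hand is taken as the one that gives the 3R boronate (its antipode is used otherwise).

Step 1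
Reactants: 1 3-methylcyclopent-2-en-1-one; 2 3-methylbutanal
Product: 5 (2S,3R)-2-(1-hydroxy-3-methylbutyl)-3-methyl-3-(4,4,5,5-tetramethyl-1,3,2-dioxaborolan-2-yl)cyclopentan-1-one (carbinol epimers), via boron enolate 3 (not isolated), via boron aldolate 4 (not isolated)
Conditions: CuCl (5 mol %), (R,R)-QuinoxP* (6 mol %), NaOtBu (10 mol %), B2pin2, THF, rt; then 2, −20 °C → rt; aq NH4Cl
Reagents that add atoms: bis(pinacolato)diboron, CC1(C)OB(OC1(C)C)B1OC(C)(C)C(C)(C)O1
Why: A monovalent copper boryl complex of the chiral bisphosphine transfers boron to C4 (enantioselective conjugate borylation), exchange with B2pin2 gives boron enolate 3, and this adds to the aldehyde on the C5 face away from the boryl group (borylative aldol), so C4 and C5 are set here.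

Step 2
Reactants: 5
Product: 6 3-methyl-1-[(1R,2R)-2-methyl-5-methylidene-2-(4,4,5,5-tetramethyl-1,3,2-dioxaborolan-2-yl)cyclopentyl]butan-1-ol (carbinol epimers)
Conditions: Zn, CH2Br2, TiCl4, THF (reagent pre-formed at 5 °C); then 5, CH2Cl2, 0 °C → rt
Reagents that add atoms: dibromomethane, BrCBr
Why: Takai–Lombardo methylenation uses a non-basic zinc/titanium methylene reagent, so the C1 ketone becomes the methylidene without enolising C5 or triggering retro-aldol cleavage, and free hydroxyls and boronic esters are tolerated.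

Step 3
Reactants: 6
Product: 7 (1S,2R)-2-(1-hydroxy-3-methylbutyl)-1-methyl-3-methylidenecyclopentan-1-ol (side-chain carbinol epimers)
Conditions: NaBO3·4H2O, THF/H2O (1:1), rt
Reagents that add atoms: sodium perborate, [Na+].[O-]OB=O
Why: Perborate oxidation of the tertiary C–B bond proceeds by 1,2-shift of C4 from boron to oxygen with retention, which fixes the C4 carbinol as 4S and leaves the alkene alone.

Step 4
Reactants: 7
Product: 8 1-[(1S,2S)-2-hydroxy-2-methyl-5-methylidenecyclopentyl]-3-methylbutan-1-one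
Conditions: Dess–Martin periodinane, NaHCO3, CH2Cl2, 0 °C → rt
Reagents that add atoms: none
Why: Dess–Martin oxidation takes only the secondary C6 carbinol to the ketone under buffered, near-neutral conditions that should not move the β,γ-alkene into conjugation or epimerise C5.

Step 5
Reactants: 8
Product: 9 3-methyl-1-[(1S,2S)-2-methyl-5-methylidene-2-(triethylsilyloxy)cyclopentyl]butan-1-one
Conditions: TESOTf, 2,6-lutidine, CH2Cl2, −78 → 0 °C
Reagents that add atoms: triethylsilyl triflate, CC[Si](CC)(CC)OS(=O)(=O)C(F)(F)F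
Why: Silyl triflate with 2,6-lutidine is the standard silylation of a hindered tertiary alcohol, and the weak base does not enolise the ketone at low temperature.

Step 6
Reactants: 10 3-methylbut-3-en-1-ol
Product: 11 3-methylbut-3-enal
Conditions: Dess–Martin periodinane, NaHCO3, CH2Cl2, 0 °C; filtered solution used at once
Reagents that add atoms: none
Why: Dess–Martin oxidation gives the volatile β,γ-unsaturated aldehyde without acid or base that would shift its alkene into conjugation.

Step 7
Reactants: 9; 11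
Product: 14 (2R,3S)-3-hydroxy-5-methyl-1-[(1S,2S)-2-methyl-5-methylidene-2-(triethylsilyloxy)cyclopentyl]-2-(propan-2-yl)hex-5-en-1-one, via boron enolate 12 (not isolated), via boron aldolate 13 (not isolated)
Conditions: Bu2BOTf, iPr2NEt, CH2Cl2, −78 → 0 °C; then 11, −78 → −20 °C; H2O2, pH 7 buffer, MeOH, 0 °C
Reagents that add atoms: none
Why: Soft enolisation with Bu2BOTf and iPr2NEt occurs at the less hindered C7 methylene to give the Z enolate 12, whose closed Zimmerman–Traxler transition state (boron aldol) gives the 7,8-syn adduct, and the C5 centre keeps its quaternary C4 neighbour away from the incoming aldehyde, which should favour the (7R,8S) isomer.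

Step 8
Reactants: 14
Product: 15 (1R,2R,3S)-5-methyl-1-[(1R,2S)-2-methyl-5-methylidene-2-(triethylsilyloxy)cyclopentyl]-2-(propan-2-yl)hex-5-ene-1,3-diol
Conditions: Me4NBH(OAc)3, MeCN/AcOH (1:1), −30 → −20 °C
Reagents that add atoms: none
Why: In the Evans–Saksena reduction the C8 hydroxyl binds the borohydride and delivers hydride to C6 through a chair transition state, giving the 6,8-anti diol and so the 6R centre.

Step 9
Reactants: 15
Product: 16 (1R,2S,3S)-3-[tert-butyl(dimethyl)silyl]oxy-5-methyl-1-[(1R,2S)-2-methyl-5-methylidene-2-(triethylsilyloxy)cyclopentyl]-2-(propan-2-yl)hex-5-en-1-ol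
Conditions: TBSOTf (1.05 equiv), 2,6-lutidine, CH2Cl2, −78 °C
Reagents that add atoms: tert-butyldimethylsilyl triflate, CC(C)(C)[Si](C)(C)OS(=O)(=O)C(F)(F)F
Why: Kinetic silylation at low temperature should pick the C8 hydroxyl, which has a methylene neighbour, over the C6 hydroxyl held between two branched carbons.

Step 10
Reactants: 16
Product: 17 (1R,2S,3S)-3-[tert-butyl(dimethyl)silyl]oxy-5-methyl-1-[(1R,2S)-2-methyl-5-methylidene-2-(triethylsilyloxy)cyclopentyl]-2-(propan-2-yl)hex-5-en-1-yl acetate
Conditions: Ac2O, Et3N, DMAP (cat.), CH2Cl2, rt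
Reagents that add atoms: acetic anhydride, CC(=O)OC(C)=O
Why: DMAP-catalysed acetylation esterifies the one remaining hydroxyl, and nothing else in 16 can be acylated.

Step 11
Reactants: 17
Product: 18 (4S,5R,6R,7S,8S)-6-acetoxy-8-[tert-butyl(dimethyl)silyl]oxy-4-(triethylsilyloxy)guai-1(10)-ene
Conditions: second-generation Grubbs catalyst RuCl2(=CHPh)(H2IMes)(PCy3) (15 mol %, in portions), toluene (0.005 M), 100 °C, argon sparge
Reagents that add atoms: none
Why: The ruthenium benzylidene first exchanges with the less hindered isopropenyl terminus at C10, the new alkylidene adds across the C1 methylidene in a [2+2] step, and the metallacyclobutane cycloreverts to release ethene and leave the C1=C10 bond. The closest known reaction type is ring-closing metathesis of two 1,1-disubstituted alkenes to tetrasubstituted cycloalkenes with N-heterocyclic-carbene ruthenium catalysts under forcing conditions. Ring B is closed as a seven-membered carbocycle by joining C1 and C10 of a chain already anchored at C5 of ring A. No stereocentre is formed, and the neutral conditions leave the five existing centres untouched. The step needs cyclisation to win over dimerisation and over alkene migration; the anchoring on ring A, the branching at C6, C7 and C8 that folds the chain, high dilution, heat and continuous removal of ethene should secure this.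

Step 12
Reactants: 18
Product: 19 (4S,5R,6R,7R,8S)-6-acetoxyguai-1(10)-ene-4,8-diol
Conditions: HF·pyridine, pyridine, THF, 0 °C → rt
Reagents that add atoms: none
Why: Buffered HF·pyridine removes both silyl ethers (fluoride-mediated desilylation) without touching the acetate, and the trans placement of O6 and O8 on ring B prevents acetyl migration.

Step 13
Reactants: 19; 20 angelic acid
Product: 22 (4S,5R,6R,7R,8S)-6-acetoxy-4-hydroxyguai-1(10)-en-8-yl (Z)-2-methylbut-2-enoate, via mixed anhydride 21 (not isolated)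
Conditions: 20, 2,4,6-trichlorobenzoyl chloride, Et3N, toluene, rt; then 19, 80 °C
Reagents that add atoms: none
Why: Yamaguchi esterification through mixed anhydride 21 acylates the secondary C8 hydroxyl while the tertiary C4 hydroxyl stays inert, and the DMAP-free conditions are the usual way to avoid Z-to-E isomerisation of the angeloyl group.

**Compound list**
1 | 3-methylcyclopent-2-en-1-one | CC1=CC(=O)CC1 | starting material
2 | 3-methylbutanal (isovaleraldehyde) | CC(C)CC=O | starting material
3 | 4,4,5,5-tetramethyl-2-{[(3R)-3-methyl-3-(4,4,5,5-tetramethyl-1,3,2-dioxaborolan-2-yl)cyclopent-1-en-1-yl]oxy}-1,3,2-dioxaborolane (boron enolate) | CC1(C)OB(OC1(C)C)OC1=C[C@@](C)(B2OC(C)(C)C(C)(C)O2)CC1 | intermediate (not isolated)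
4 | O-pinacolboryl aldolate of 5 | CC(C)CC(OB1OC(C)(C)C(C)(C)O1)[C@H]1C(=O)CC[C@]1(C)B1OC(C)(C)C(C)(C)O1 | intermediate (not isolated)
5 | (2S,3R)-2-(1-hydroxy-3-methylbutyl)-3-methyl-3-(4,4,5,5-tetramethyl-1,3,2-dioxaborolan-2-yl)cyclopentan-1-one, carbinol epimers | CC(C)CC(O)[C@H]1C(=O)CC[C@]1(C)B1OC(C)(C)C(C)(C)O1 | intermediate
6 | 3-methyl-1-[(1R,2R)-2-methyl-5-methylidene-2-(4,4,5,5-tetramethyl-1,3,2-dioxaborolan-2-yl)cyclopentyl]butan-1-ol, carbinol epimers | CC(C)CC(O)[C@H]1C(=C)CC[C@]1(C)B1OC(C)(C)C(C)(C)O1 | intermediate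
7 | (1S,2R)-2-(1-hydroxy-3-methylbutyl)-1-methyl-3-methylidenecyclopentan-1-ol, side-chain carbinol epimers | CC(C)CC(O)[C@H]1C(=C)CC[C@]1(C)O | intermediate
8 | 1-[(1S,2S)-2-hydroxy-2-methyl-5-methylidenecyclopentyl]-3-methylbutan-1-one | CC(C)CC(=O)[C@H]1C(=C)CC[C@]1(C)O | intermediate
9 | 3-methyl-1-[(1S,2S)-2-methyl-5-methylidene-2-(triethylsilyloxy)cyclopentyl]butan-1-one | CC(C)CC(=O)[C@H]1C(=C)CC[C@]1(C)O[Si](CC)(CC)CC | intermediate
10 | 3-methylbut-3-en-1-ol | CC(=C)CCO | starting material
11 | 3-methylbut-3-enal | CC(=C)CC=O | intermediate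
12 | (Z)-dibutylboron enolate of 9 | CCCCB(CCCC)O/C(=C\C(C)C)[C@H]1C(=C)CC[C@]1(C)O[Si](CC)(CC)CC | intermediate (not isolated)
13 | O-dibutylboryl aldolate of 14 | CCCCB(CCCC)O[C@@H](CC(C)=C)[C@@H](C(C)C)C(=O)[C@H]1C(=C)CC[C@]1(C)O[Si](CC)(CC)CC | intermediate (not isolated)
14 | (2R,3S)-3-hydroxy-5-methyl-1-[(1S,2S)-2-methyl-5-methylidene-2-(triethylsilyloxy)cyclopentyl]-2-(propan-2-yl)hex-5-en-1-one | O[C@@H](CC(C)=C)[C@@H](C(C)C)C(=O)[C@H]1C(=C)CC[C@]1(C)O[Si](CC)(CC)CC | intermediate
15 | (1R,2R,3S)-5-methyl-1-[(1R,2S)-2-methyl-5-methylidene-2-(triethylsilyloxy)cyclopentyl]-2-(propan-2-yl)hex-5-ene-1,3-diol | O[C@@H](CC(C)=C)[C@@H](C(C)C)[C@@H](O)[C@H]1C(=C)CC[C@]1(C)O[Si](CC)(CC)CC | intermediate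
16 | (1R,2S,3S)-3-[tert-butyl(dimethyl)silyl]oxy-5-methyl-1-[(1R,2S)-2-methyl-5-methylidene-2-(triethylsilyloxy)cyclopentyl]-2-(propan-2-yl)hex-5-en-1-ol | CC(C)(C)[Si](C)(C)O[C@@H](CC(C)=C)[C@@H](C(C)C)[C@@H](O)[C@H]1C(=C)CC[C@]1(C)O[Si](CC)(CC)CC | intermediate
17 | (1R,2S,3S)-3-[tert-butyl(dimethyl)silyl]oxy-5-methyl-1-[(1R,2S)-2-methyl-5-methylidene-2-(triethylsilyloxy)cyclopentyl]-2-(propan-2-yl)hex-5-en-1-yl acetate (metathesis precursor) | CC(C)(C)[Si](C)(C)O[C@@H](CC(C)=C)[C@@H](C(C)C)[C@@H](OC(C)=O)[C@H]1C(=C)CC[C@]1(C)O[Si](CC)(CC)CC | intermediate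
18 | (4S,5R,6R,7S,8S)-6-acetoxy-8-[tert-butyl(dimethyl)silyl]oxy-4-(triethylsilyloxy)guai-1(10)-ene (metathesis product) | CC(C)(C)[Si](C)(C)O[C@H]1CC(C)=C2CC[C@](C)(O[Si](CC)(CC)CC)[C@H]2[C@H](OC(C)=O)[C@@H]1C(C)C | intermediate
19 | (4S,5R,6R,7R,8S)-6-acetoxyguai-1(10)-ene-4,8-diol | O[C@H]1CC(C)=C2CC[C@](C)(O)[C@H]2[C@H](OC(C)=O)[C@@H]1C(C)C | intermediate
20 | angelic acid, (Z)-2-methylbut-2-enoic acid | C/C=C(/C)C(=O)O | starting material
21 | angelic 2,4,6-trichlorobenzoic anhydride | C/C=C(/C)C(=O)OC(=O)c1c(Cl)cc(Cl)cc1Cl | intermediate (not isolated)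
22 | (4S,5R,6R,7R,8S)-6-acetoxy-4-hydroxyguai-1(10)-en-8-yl (Z)-2-methylbut-2-enoate | C/C=C(/C)C(=O)O[C@H]1CC(C)=C2CC[C@](C)(O)[C@H]2[C@H](OC(C)=O)[C@@H]1C(C)C | target

**Count**
Total steps: 13. Longest linear sequence: 12 steps (steps 1–5 and 7–13, from 1).

**Steps most likely to fail**

Step 11. The bulky ruthenium alkylidene may fail to engage the C1 methylidene next to the crowded C5, so that catalyst decay, hydride-induced alkene migration or intermolecular metathesis outrun the tetrasubstituted closure. The fallback closes ring B reductively from two carbonyl groups. It sets out from 17: ozonolysis of both methylidene groups (O3, CH2Cl2/MeOH, −78 °C; Me2S) gives the diketone (1R,2S,3S)-3-[tert-butyl(dimethyl)silyl]oxy-1-[(1R,2S)-2-methyl-5-oxo-2-(triethylsilyloxy)cyclopentyl]-5-oxo-2-(propan-2-yl)hexyl acetate F1. Intramolecular McMurry coupling (TiCl3(DME)1.5, Zn–Cu couple, DME, reflux, slow addition) then joins C1 and C10 and returns to the route at 18.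

Step 7. The amine/boron triflate pair may deprotonate the doubly activated C5–H instead of C7, which would pull the C1 alkene into conjugation, scramble C5 or expel the C4 silyloxy group; the amine may also isomerise aldehyde 11. The fallback makes the C7 enolate regiospecifically and without base, by 1,4-reduction of an enone. It sets out from 1 and returns at 14.
- With 3-methylbut-2-enal in place of 2, the step 1 protocol gives (2S,3R)-2-(1-hydroxy-3-methylbut-2-en-1-yl)-3-methyl-3-(4,4,5,5-tetramethyl-1,3,2-dioxaborolan-2-yl)cyclopentan-1-one F2.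
- The conditions of steps 2 and 3 give the methylidene boronate 3-methyl-1-[(1R,2R)-2-methyl-5-methylidene-2-(4,4,5,5-tetramethyl-1,3,2-dioxaborolan-2-yl)cyclopentyl]but-2-en-1-ol F3 and then the diol (1S,2R)-2-(1-hydroxy-3-methylbut-2-en-1-yl)-1-methyl-3-methylidenecyclopentan-1-ol F4.
- MnO2 (CH2Cl2, rt) oxidises the allylic carbinol to the enone 1-[(1S,2S)-2-hydroxy-2-methyl-5-methylidenecyclopentyl]-3-methylbut-2-en-1-one F5, and TESOTf/2,6-lutidine gives its triethylsilyl ether F6.
- Catecholborane (THF, rt) adds hydride 1,4 through the s-cis enone to give the (Z)-catecholboron enolate F7, and 11 (−78 °C → rt, pH 7 buffer) then gives the syn aldol 14.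

Step 13. Acylation of the hindered C8 hydroxyl may be slow, and prolonged heating of the activated angeloyl unit may isomerise it to the E (tigloyl) ester. The fallback builds the Z alkene on an ester already in place. It sets out from 19: esterification with 2-[bis(2,2,2-trifluoroethoxy)phosphoryl]propanoic acid (DCC, DMAP cat., CH2Cl2, rt) gives (4S,5R,6R,7R,8S)-6-acetoxy-4-hydroxyguai-1(10)-en-8-yl 2-[bis(2,2,2-trifluoroethoxy)phosphoryl]propanoate F8. Still–Gennari olefination with acetaldehyde (KHMDS, 18-crown-6, THF, −78 °C) gives the Z enoate and returns to the route at 22.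

**Further compounds**
F1 | step 11 | (1R,2S,3S)-3-[tert-butyl(dimethyl)silyl]oxy-1-[(1R,2S)-2-methyl-5-oxo-2-(triethylsilyloxy)cyclopentyl]-5-oxo-2-(propan-2-yl)hexyl acetate | CC(C)(C)[Si](C)(C)O[C@@H](CC(C)=O)[C@@H](C(C)C)[C@@H](OC(C)=O)[C@H]1C(=O)CC[C@]1(C)O[Si](CC)(CC)CC
F2 | step 7 | (2S,3R)-2-(1-hydroxy-3-methylbut-2-en-1-yl)-3-methyl-3-(4,4,5,5-tetramethyl-1,3,2-dioxaborolan-2-yl)cyclopentan-1-one, carbinol epimers | CC(C)=CC(O)[C@H]1C(=O)CC[C@]1(C)B1OC(C)(C)C(C)(C)O1
F3 | step 7 | 3-methyl-1-[(1R,2R)-2-methyl-5-methylidene-2-(4,4,5,5-tetramethyl-1,3,2-dioxaborolan-2-yl)cyclopentyl]but-2-en-1-ol, carbinol epimers | CC(C)=CC(O)[C@H]1C(=C)CC[C@]1(C)B1OC(C)(C)C(C)(C)O1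
F4 | step 7 | (1S,2R)-2-(1-hydroxy-3-methylbut-2-en-1-yl)-1-methyl-3-methylidenecyclopentan-1-ol, side-chain carbinol epimers | CC(C)=CC(O)[C@H]1C(=C)CC[C@]1(C)O
F5 | step 7 | 1-[(1S,2S)-2-hydroxy-2-methyl-5-methylidenecyclopentyl]-3-methylbut-2-en-1-one | CC(C)=CC(=O)[C@H]1C(=C)CC[C@]1(C)O
F6 | step 7 | 3-methyl-1-[(1S,2S)-2-methyl-5-methylidene-2-(triethylsilyloxy)cyclopentyl]but-2-en-1-one | CC(C)=CC(=O)[C@H]1C(=C)CC[C@]1(C)O[Si](CC)(CC)CC
F7 | step 7 | (Z)-catecholboron enolate of 9 | c1ccc2OB(Oc2c1)O/C(=C\C(C)C)[C@H]1C(=C)CC[C@]1(C)O[Si](CC)(CC)CC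
F8 | step 13 | (4S,5R,6R,7R,8S)-6-acetoxy-4-hydroxyguai-1(10)-en-8-yl 2-[bis(2,2,2-trifluoroethoxy)phosphoryl]propanoate | CC(C(=O)O[C@H]1CC(C)=C2CC[C@](C)(O)[C@H]2[C@H](OC(C)=O)[C@@H]1C(C)C)P(=O)(OCC(F)(F)F)OCC(F)(F)F
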